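Target 17 is (2R)-2-{(5S)-5-[(formyloxy)methyl]-6-oxo-2-[(1S)-1,3,3-trimethylcyclohexyl]cyclohex-1-en-1-yl}propanoic acid. Ring A is the trimethylcyclohexane and ring B the cyclohexenone. Ring-B locants used in the text: C1 = C=O, C2 carries the propanoic acid, C3 carries ring A, C6 carries CH2OCHO. C1′ is the quaternary carbon.

## Retrosynthetic overview
1. Cut the CH2–OCHO carbon–oxygen bond: target ⇒ HCO2H + α′-methylene dienone acid. A catalytic hydro-formyloxylation with face-selective protonation sets C6.
2. α′-Methylene ⇒ enone acid (Mannich/elimination). CH(CH3)CO2H ⇒ 2-(enon-2-yl)acrylic acid, where asymmetric hydrogenation sets the acid centre.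
3. C2–C(acrylate) ⇒ diosphenol triflate + α-stannylacrylate (Stille coupling).
4. C3–C1′ ⇒ [3,3] shift of an allyl enol ether. That ether is cut at its allyl C–O bond (Mitsunobu inversion) into (R)-isophorol + cyclohexane-1,2-dione, so the C–O stereocentre is relayed to the quaternary carbon.
5. No ring is formed. Ring A is bought as isophorone and ring B as cyclohexane-1,2-dione; they are joined first through O, then through C.

Assumption: the sense of induction in steps 1 and 7 follows the closest models (alkenyl arm as the large group in the CBS reduction, 2-arylacrylic acids in the hydrogenation); the mirror-image catalyst is equally available in each case. In step 9 both pseudoenantiomers of the catalyst are available, and the one that gives the drawn configuration is used.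

## Route

Step 1
Reactants: 1 isophorone
Product: 2 (R)-isophorol [(1R)-3,5,5-trimethylcyclohex-2-en-1-ol]
Conditions: (S)-2-methyl-CBS-oxazaborolidine (10 mol%), BH3·SMe2 (0.6 equiv), THF, −20 °C; MeOH, then aqueous work-up
Reagents that add atoms: none
Why: Corey–Bakshi–Shibata reduction, in which the oxazaborolidine–borane complex binds the carbonyl lone pair anti to the alkenyl arm and delivers hydride to one face in a strictly 1,2 sense, setting C1 as R.

Step 2
Reactants: 2 (R)-isophorol; 3 cyclohexane-1,2-dione (reacts as its enol)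
Product: 4 2-{[(1S)-3,5,5-trimethylcyclohex-2-en-1-yl]oxy}cyclohex-2-en-1-one
Conditions: PPh3 (1.3 equiv), DIAD (1.3 equiv), 3 (1.2 equiv), toluene, −20 °C to rt
Reagents that add atoms: none
Why: Mitsunobu reaction, in which the acidic enol O–H of 3 (pKa about 10) displaces the oxyphosphonium group by SN2 at the secondary allylic carbon (SN2′ attack would have to hit the methyl-bearing terminus), forming the allyl–O bond with inversion from R to S.

Step 3
Reactants: 4 allyl enol ether
Product: 6 2-hydroxy-3-[(1R)-1,5,5-trimethylcyclohex-2-en-1-yl]cyclohex-2-en-1-one, via 1,2-diketone tautomer 5 (not isolated)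
Conditions: Eu(fod)3 (10 mol%), toluene, 100 °C
Reagents that add atoms: none
Why: Lewis-acid-assisted Claisen rearrangement of a diosphenol allyl ether, where chelation of the 2-alkoxy enone lowers the barrier and ring A forces a suprafacial [3,3] shift, so the C3–C1′ bond forms on the face that carried the C–O bond and the S carbinol centre becomes the R quaternary centre before 5 enolises to the tetrasubstituted diosphenol.

Step 4
Reactants: 6 diosphenol
Product: 7 6-oxo-2-[(1R)-1,5,5-trimethylcyclohex-2-en-1-yl]cyclohex-1-en-1-yl trifluoromethanesulfonate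
Conditions: Tf2O (1.2 equiv), pyridine (3 equiv), CH2Cl2, −78 to 0 °C
Reagents that add atoms: triflic anhydride O=S(=O)(OS(=O)(=O)C(F)(F)F)C(F)(F)F
Why: O-sulfonylation of the enol traps the dominant tetrasubstituted tautomer as the enol triflate and touches no stereocentre.

Step 5
Reactants: 8 methyl propiolate
Product: 9 methyl 2-(tributylstannyl)prop-2-enoate
Conditions: Bu3SnH (1.05 equiv), Pd(PPh3)4 (1 mol%), THF, 0 °C to rt; chromatography removes the minor β-isomer
Reagents that add atoms: tributyltin hydride CCCC[SnH](CCCC)CCCC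
Why: Palladium-catalysed syn hydrostannation of an alkynoate sends hydride to the electrophilic β-carbon and tin mainly to the α-carbon.

Step 6
Reactants: 7 enol triflate; 9 stannylacrylate (1.5 equiv)
Product: 11 2-{6-oxo-2-[(1R)-1,5,5-trimethylcyclohex-2-en-1-yl]cyclohex-1-en-1-yl}prop-2-enoic acid, via methyl ester 10 (not isolated)
Conditions: Pd(PPh3)4 (10 mol%), CuCl (5 equiv), LiCl (6 equiv), DMSO, 60 °C; then LiOH (5 equiv), THF/H2O, rt; HCl work-up with acid–base extraction
Reagents that add atoms: lithium hydroxide [Li+].[OH-]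
Why: CuCl/LiCl-accelerated Stille coupling, the variant made for congested enol triflates and 1-substituted vinylstannanes, joins C2 to the acrylate α-carbon, and saponification in the same flask frees the acid so that extraction removes the tin residues.

Step 7
Reactants: 11 acrylic acid
Product: 13 (2R)-2-{6-oxo-2-[(1S)-1,3,3-trimethylcyclohexyl]cyclohex-1-en-1-yl}propanoic acid, via ring-A-unsaturated propanoic acid 12 (not isolated)
Conditions: Ru(OAc)2[(R)-H8-BINAP] (1 mol%), H2 (100 atm), MeOH, rt; vent, then Pd/C (5 mol% Pd), H2 (1 atm), rt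
Reagents that add atoms: none
Why: Noyori-type carboxylate-directed asymmetric hydrogenation reduces only the 1,1-disubstituted acrylic alkene and the (R)-ligand gives the R acid centre as with 2-arylacrylic acids, after which Pd/C saturates only the cis-disubstituted ring-A alkene (the untouched quaternary centre changes descriptor from R to S) because the tetrasubstituted shielded enone alkene is inert.

Step 8
Reactants: 13 enone acid
Product: 16 (2R)-2-{5-methylidene-6-oxo-2-[(1S)-1,3,3-trimethylcyclohexyl]cyclohex-1-en-1-yl}propanoic acid, via Mannich base 14 (not isolated), via amine N-oxide 15 (not isolated)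
Conditions: LiN(iPr)2 (2.1 equiv, commercial solution), THF, −78 °C; Me2N=CH2 I (1.3 equiv), −78 °C to rt; evaporate; mCPBA (1.2 equiv), CH2Cl2, 0 °C to rt; dilute HCl work-up; use at once
Reagents that add atoms: Eschenmoser's salt C=[N+](C)C.[I-]
Why: Kinetic α′-deprotonation of the lithium carboxylate at C6 (the carboxylate α-H is several pK units less acidic, so the R centre is kept), a Mannich reaction with Eschenmoser's salt and Cope-type elimination of the β-amino ketone N-oxide together give the exocyclic methylene.

Step 9
Reactants: 16 α′-methylene dienone acid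
Product: 17 (2R)-2-{(5S)-5-[(formyloxy)methyl]-6-oxo-2-[(1S)-1,3,3-trimethylcyclohexyl]cyclohex-1-en-1-yl}propanoic acid
Conditions: HCO2H (10 equiv), N-[3,5-bis(trifluoromethyl)phenyl]squaramide of 9-amino-9-deoxy-epi-quinidine or 9-amino-9-deoxy-epi-quinine (10 mol%, whichever leads to the S centre at C6), toluene, −20 °C; short silica plug, evaporate
Reagents that add atoms: formic acid O=CO
Why: Proposed new method: catalytic stereocontrolled hydro-formyloxylation of an α′-methylene enone, in which the quinuclidinium/formate ion pair and the squaramide N–H donors hold formate next to the ring-locked s-cis C1(=O)–C6(=CH2) unit, formate adds to the unhindered CH2 terminus (C3 of the other enone arm is blocked by ring A and the internal CO2H could only close a strained bridged seven-membered lactone), and the catalyst-bound dienolate is protonated by the adjacent quinuclidinium N–H on the Re face of C6 to give 6S faster than it reverts, while the formic acid buffer keeps the medium too weakly basic for E1cB loss of formate or C6 epimerisation; the closest known reaction types are the amine- or phosphine-catalysed racemic oxa-Michael addition of carboxylic acids to vinyl ketones and the squaramide-catalysed sulfa-Michael addition/enantioselective protonation of α-substituted enones.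

## Compound list
1 | isophorone (3,5,5-trimethylcyclohex-2-en-1-one) | CC1=CC(=O)CC(C)(C)C1 | starting material
2 | (R)-isophorol [(1R)-3,5,5-trimethylcyclohex-2-en-1-ol] | CC1=C[C@H](O)CC(C)(C)C1 | intermediate
3 | cyclohexane-1,2-dione | O=C1CCCCC1=O | starting material
4 | 2-{[(1S)-3,5,5-trimethylcyclohex-2-en-1-yl]oxy}cyclohex-2-en-1-one | CC1=C[C@@H](OC2=CCCCC2=O)CC(C)(C)C1 | intermediate
5 | 3-[(1R)-1,5,5-trimethylcyclohex-2-en-1-yl]cyclohexane-1,2-dione (C3 configuration undefined and lost on enolisation; not isolated) | O=C1CCCC([C@@]2(C)C=CCC(C)(C)C2)C1=O | intermediate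
6 | 2-hydroxy-3-[(1R)-1,5,5-trimethylcyclohex-2-en-1-yl]cyclohex-2-en-1-one | OC1=C([C@@]2(C)C=CCC(C)(C)C2)CCCC1=O | intermediate
7 | 6-oxo-2-[(1R)-1,5,5-trimethylcyclohex-2-en-1-yl]cyclohex-1-en-1-yl trifluoromethanesulfonate | O=C1CCCC([C@@]2(C)C=CCC(C)(C)C2)=C1OS(=O)(=O)C(F)(F)F | intermediate
8 | methyl propiolate | C#CC(=O)OC | starting material
9 | methyl 2-(tributylstannyl)prop-2-enoate | C=C(C(=O)OC)[Sn](CCCC)(CCCC)CCCC | intermediate
10 | methyl 2-{6-oxo-2-[(1R)-1,5,5-trimethylcyclohex-2-en-1-yl]cyclohex-1-en-1-yl}prop-2-enoate (not isolated) | C=C(C(=O)OC)C1=C([C@@]2(C)C=CCC(C)(C)C2)CCCC1=O | intermediate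
11 | 2-{6-oxo-2-[(1R)-1,5,5-trimethylcyclohex-2-en-1-yl]cyclohex-1-en-1-yl}prop-2-enoic acid | C=C(C(=O)O)C1=C([C@@]2(C)C=CCC(C)(C)C2)CCCC1=O | intermediate
12 | (2R)-2-{6-oxo-2-[(1R)-1,5,5-trimethylcyclohex-2-en-1-yl]cyclohex-1-en-1-yl}propanoic acid (not isolated) | C[C@@H](C(=O)O)C1=C([C@@]2(C)C=CCC(C)(C)C2)CCCC1=O | intermediate
13 | (2R)-2-{6-oxo-2-[(1S)-1,3,3-trimethylcyclohexyl]cyclohex-1-en-1-yl}propanoic acid | C[C@@H](C(=O)O)C1=C([C@@]2(C)CCCC(C)(C)C2)CCCC1=O | intermediate
14 | (2R)-2-{5-[(dimethylamino)methyl]-6-oxo-2-[(1S)-1,3,3-trimethylcyclohexyl]cyclohex-1-en-1-yl}propanoic acid (C5 epimers; not isolated) | C[C@@H](C(=O)O)C1=C([C@@]2(C)CCCC(C)(C)C2)CCC(CN(C)C)C1=O | intermediate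
15 | N-oxide of 14 (C5 epimers; not isolated) | C[C@@H](C(=O)O)C1=C([C@@]2(C)CCCC(C)(C)C2)CCC(C[N+](C)(C)[O-])C1=O | intermediate
16 | (2R)-2-{5-methylidene-6-oxo-2-[(1S)-1,3,3-trimethylcyclohexyl]cyclohex-1-en-1-yl}propanoic acid | C[C@@H](C(=O)O)C1=C([C@@]2(C)CCCC(C)(C)C2)CCC(=C)C1=O | intermediate
17 | (2R)-2-{(5S)-5-[(formyloxy)methyl]-6-oxo-2-[(1S)-1,3,3-trimethylcyclohexyl]cyclohex-1-en-1-yl}propanoic acid | C[C@@H](C(=O)O)C1=C([C@@]2(C)CCCC(C)(C)C2)CC[C@@H](COC=O)C1=O | target

## Step count and risks
Total steps: 9. Longest linear sequence: 8 (steps 1–4 and 6–9; step 5 is a one-step side branch).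

**Step 2 (Mitsunobu etherification).**
- Risk: the oxyphosphonium salt of this methyl-stabilised allylic system may ionise, which would erode the ee that is later relayed to C1′. C-alkylation or elimination to the diene can also compete.
- Fallback, from 1 back to 4: 1 is reduced with the enantiomeric (R)-2-methyl-CBS-oxazaborolidine/BH3·SMe2 to (S)-isophorol F1. This is acylated with methyl chloroformate/pyridine to methyl (1S)-3,5,5-trimethylcyclohex-2-en-1-yl carbonate F2.
- 3 is then O-allylated with F2 under zerovalent palladium catalysis (Pd2(dba)3, PPh3, THF, rt). Ionisation and attack each proceed with inversion and the enolate oxygen attacks the less substituted allyl terminus, so net retention gives the same (S)-ether 4.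

**Step 6 (Stille coupling).**
- Risk: the triflate carbon sits between the carbonyl and a carbon bearing a tert-alkyl group, and the stannane is itself 1-substituted. Transmetalation or reductive elimination may stall and triflate reduction may take over.
- Fallback, from 7 back to 11: the slim, linear alkyne partner is used instead. Sonogashira coupling of 7 with trimethylsilylacetylene (PdCl2(PPh3)2, CuI, Et3N, THF) gives 2-[(trimethylsilyl)ethynyl]-3-[(1R)-1,5,5-trimethylcyclohex-2-en-1-yl]cyclohex-2-en-1-one F3.
- K2CO3/MeOH then gives 2-ethynyl-3-[(1R)-1,5,5-trimethylcyclohex-2-en-1-yl]cyclohex-2-en-1-one F4. Markovnikov hydroxycarbonylation (Pd(OAc)2, 2-(diphenylphosphino)pyridine, CH3SO3H, CO 30 atm, H2O/THF, 60 °C) places CO2H on the internal alkyne carbon and gives 11.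

**Step 9 (new reaction).**
- Risk: formate is a weak nucleophile, the addition is reversible, excess achiral acid can protonate the dienolate outside the catalyst, and face control is unproven.
- Fallback with known chemistry, from 13 to 17: the dilithio species of 13 (LiN(iPr)2, 2.1 equiv, THF, −78 °C) is treated with gaseous formaldehyde in an aldol reaction. This gives (2R)-2-{(5S)-5-(hydroxymethyl)-6-oxo-2-[(1S)-1,3,3-trimethylcyclohexyl]cyclohex-1-en-1-yl}propanoic acid F5 together with its (5R) epimer F6.
- The two diastereomers are separated by chromatography, and F6 is re-equilibrated with catalytic Et3N and recycled. F5 is O-formylated with preformed acetic formic anhydride/pyridine at 0 °C to give 17; any mixed anhydride at the acid is hydrolysed on work-up.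

Further compounds
F1 | step 2 | (S)-isophorol [(1S)-3,5,5-trimethylcyclohex-2-en-1-ol] | CC1=C[C@@H](O)CC(C)(C)C1
F2 | step 2 | methyl (1S)-3,5,5-trimethylcyclohex-2-en-1-yl carbonate | CC1=C[C@@H](OC(=O)OC)CC(C)(C)C1
F3 | step 6 | 2-[(trimethylsilyl)ethynyl]-3-[(1R)-1,5,5-trimethylcyclohex-2-en-1-yl]cyclohex-2-en-1-one | C[Si](C)(C)C#CC1=C([C@@]2(C)C=CCC(C)(C)C2)CCCC1=O
F4 | step 6 | 2-ethynyl-3-[(1R)-1,5,5-trimethylcyclohex-2-en-1-yl]cyclohex-2-en-1-one | C#CC1=C([C@@]2(C)C=CCC(C)(C)C2)CCCC1=O
F5 | step 9 | (2R)-2-{(5S)-5-(hydroxymethyl)-6-oxo-2-[(1S)-1,3,3-trimethylcyclohexyl]cyclohex-1-en-1-yl}propanoic acid | C[C@@H](C(=O)O)C1=C([C@@]2(C)CCCC(C)(C)C2)CC[C@@H](CO)C1=O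
F6 | step 9 | (2R)-2-{(5R)-5-(hydroxymethyl)-6-oxo-2-[(1S)-1,3,3-trimethylcyclohexyl]cyclohex-1-en-1-yl}propanoic acid | C[C@@H](C(=O)O)C1=C([C@@]2(C)CCCC(C)(C)C2)CC[C@H](CO)C1=O
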